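**Retrosynthetic overview**
- 16 ⇒ 15: the C17–C19 bond is made last, by a photochemical decarboxylative, dehydrogenative hydroxymethylation of the butenolide β-C–H with glycolic acid.
- 15 ⇒ 12: the butenolide C17=C18 unsaturation comes from selenoxide elimination of the saturated lactone.
- 12 ⇒ 9 + 11: the C14–C15 bond is made by Ni-catalysed electroreductive alkenyl–alkyl coupling; C16 is bought in lactone 10 (from L-glutamic acid).
- 9 ⇒ 5 + 6: the C12–C13 bond and the (Z)-alkene come from anti-carbomagnesiation of propargyl alcohol and iodinolysis; 5 comes from (+)-sclareolide 1, which supplies C5 and C10.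
- Rings: rings A and B are bought in 1 and the five-membered lactone ring in 10; no ring is built, the lactone is only dehydrogenated (step 7) after fragment union.

Assumption: positional labels are C8=C9 (ring alkene), C11–C12 (ethylene), C13=C14 (side-chain alkene, CH2OH on C13), C15 (CH2), C16 (lactone CH–O), C17 (ring carbon next to C16), C18 (ring CH next to the carbonyl C20), C19 (CH2OH carbon on C17); compounds 1, 6 and 10 are bought.

**Route**

Step 1
Reactants: 1 (+)-sclareolide
Product: 3 methyl 2-[(4aS,8aS)-2,5,5,8a-tetramethyl-3,4,4a,5,6,7,8,8a-octahydronaphthalen-1-yl]acetate, via ring-opened acid 2 (not isolated)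
Conditions: conc. H2SO4 (1.5 equiv), MeOH, reflux, 36 h; AgNO3–SiO2 chromatography to remove minor alkene isomers
Reagents that add atoms: methanol, CO
Why: Acid-catalysed alkyl–oxygen cleavage of the tertiary lactone gives the C8 cation, E1 loss of H9 with acid equilibration favours the tetrasubstituted 8,9-alkene, and the freed acid undergoes Fischer esterification; C5 and C10 are untouched and the C8 and C9 stereocentres are erased on purpose.

Step 2
Reactants: 3 methyl 2-[(4aS,8aS)-2,5,5,8a-tetramethyl-3,4,4a,5,6,7,8,8a-octahydronaphthalen-1-yl]acetate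
Product: 4 2-[(4aS,8aS)-2,5,5,8a-tetramethyl-3,4,4a,5,6,7,8,8a-octahydronaphthalen-1-yl]ethan-1-ol
Conditions: LiAlH4, THF, 0 °C to rt
Reagents that add atoms: none
Why: Standard LiAlH4 ester reduction; the isolated tetrasubstituted alkene is inert and no stereocentre is involved.

Step 3
Reactants: 4 2-[(4aS,8aS)-2,5,5,8a-tetramethyl-3,4,4a,5,6,7,8,8a-octahydronaphthalen-1-yl]ethan-1-ol
Product: 5 (4aS,8aS)-1-(2-bromoethyl)-2,5,5,8a-tetramethyl-3,4,4a,5,6,7,8,8a-octahydronaphthalene
Conditions: CBr4, PPh3, CH2Cl2, 0 °C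
Reagents that add atoms: carbon tetrabromide, BrC(Br)(Br)Br
Why: Appel bromination runs by SN2 on the primary alkoxyphosphonium ion under neutral conditions, so no cation that could engage the homoallylic alkene is formed.

Step 4
Reactants: 5 (4aS,8aS)-1-(2-bromoethyl)-2,5,5,8a-tetramethyl-3,4,4a,5,6,7,8,8a-octahydronaphthalene; 6 propargyl alcohol (prop-2-yn-1-ol)
Product: 9 (Z)-3-iodo-2-{2-[(4aS,8aS)-2,5,5,8a-tetramethyl-3,4,4a,5,6,7,8,8a-octahydronaphthalen-1-yl]ethyl}prop-2-en-1-ol, via Grignard reagent 7 (not isolated), via vinylmagnesium chelate 8 (not isolated)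
Conditions: Mg turnings, THF, rt; add to 6 (1.5 equiv) pre-treated with EtMgBr (1.5 equiv, THF, 0 °C), CuI (10 mol %), THF, rt, 16 h; then I2, −20 to 0 °C
Reagents that add atoms: iodine, II
Why: CuI-catalysed anti-carbomagnesiation of the magnesium alkoxide of propargyl alcohol (Duboudin-type) puts the alkyl group on the carbinol-bearing alkyne carbon and magnesium on the terminus in a five-membered chelate, so iodinolysis with retention fixes the C13=C14 geometry with iodine cis to CH2OH (the homoallyl–cyclopropylcarbinyl shuffle of 7 is degenerate).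

Step 5
Reactants: 10 (S)-5-(hydroxymethyl)dihydrofuran-2(3H)-one
Product: 11 (S)-5-(iodomethyl)dihydrofuran-2(3H)-one
Conditions: I2, PPh3, imidazole, CH2Cl2, 0 °C to rt
Reagents that add atoms: iodine, II
Why: Appel iodination of the primary alcohol by SN2 at CH2; the adjacent bought stereocentre (the future C16) is not touched.

Step 6
Reactants: 9 (Z)-3-iodo-2-{2-[(4aS,8aS)-2,5,5,8a-tetramethyl-3,4,4a,5,6,7,8,8a-octahydronaphthalen-1-yl]ethyl}prop-2-en-1-ol; 11 (S)-5-(iodomethyl)dihydrofuran-2(3H)-one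
Product: 12 (S)-5-[(Z)-3-(hydroxymethyl)-5-((4aS,8aS)-2,5,5,8a-tetramethyl-3,4,4a,5,6,7,8,8a-octahydronaphthalen-1-yl)pent-2-en-1-yl]dihydrofuran-2(3H)-one
Conditions: NiBr2(DME) (10 mol %), 4,4'-di-tert-butyl-2,2'-bipyridine (12 mol %), NaI (0.2 M), DMA, undivided cell, Zn anode, Ni-foam cathode, 5 mA, 2.5 F/mol, rt; 11 (1.5 equiv)
Reagents that add atoms: none
Why: In this Ni-catalysed electroreductive cross-electrophile coupling, zerovalent nickel inserts into the alkenyl C–I bond with retention of geometry, the primary iodide is converted into a β-acyloxyalkyl radical that has no ring alkene to rearrange onto (the reason the lactone is coupled in its saturated form), and radical capture with reductive elimination forms the C14–C15 bond while C16 keeps its bought configuration.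

Step 7
Reactants: 12 (S)-5-[(Z)-3-(hydroxymethyl)-5-((4aS,8aS)-2,5,5,8a-tetramethyl-3,4,4a,5,6,7,8,8a-octahydronaphthalen-1-yl)pent-2-en-1-yl]dihydrofuran-2(3H)-one
Product: 15 (R)-5-[(Z)-3-(hydroxymethyl)-5-((4aS,8aS)-2,5,5,8a-tetramethyl-3,4,4a,5,6,7,8,8a-octahydronaphthalen-1-yl)pent-2-en-1-yl]furan-2(5H)-one, via alpha-selenide 13 (not isolated), via selenoxide 14 (not isolated)
Conditions: LiN(i-Pr)2 (2.2 equiv), THF, −78 °C; PhSeBr (1.1 equiv), −78 °C; H2O quench; crude in THF–MeOH–H2O, NaIO4, NaHCO3, 0 °C to rt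
Reagents that add atoms: none
Why: Kinetic deprotonation (alkoxide plus lactone enolate), α-selenenylation and selenoxide syn-elimination, which can only run toward C17, give the conjugated butenolide; C16 is never deprotonated, and periodate does not epoxidise the two alkenes.

Step 8
Reactants: 15 (R)-5-[(Z)-3-(hydroxymethyl)-5-((4aS,8aS)-2,5,5,8a-tetramethyl-3,4,4a,5,6,7,8,8a-octahydronaphthalen-1-yl)pent-2-en-1-yl]furan-2(5H)-one
Product: 16 16-epi-luffarin L
Conditions: glycolic acid (3 equiv), K2HPO4 (20 mol %), Ir[dF(CF3)ppy]2(dtbbpy)PF6 (2 mol %), Co(dmgH)2(py)Cl (8 mol %), MeCN–H2O 9:1, 450 nm LEDs, Ar, rt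
Reagents that add atoms: glycolic acid, OCC(=O)O
Why: Proposed new method: the photoexcited iridium complex oxidises glycolate, loss of CO2 gives the nucleophilic hydroxymethyl radical, which adds to the electron-poor butenolide β-carbon C17 (the only polarity-matched alkene in 15), and the α-lactonyl radical at C18 is intercepted by divalent cobaloxime, which removes the C17 hydrogen (the only β-hydrogen) and restores the conjugated C17=C18 bond, while the cobalt hydride releases H2 and the reduced photocatalyst returns cobalt to the divalent state, so the net change is a redox-neutral exchange of C–H for C–CH2OH that forms the C17–C19 bond without touching C16; the closest known reaction types are the photoredox/cobaloxime decarboxylative Heck-type coupling of aliphatic acids with styrenes and the photochemical Giese addition of hydroxymethyl radicals to butenolides, whose merger on an electron-poor cyclic acceptor with an α-hydroxy acid has not been shown.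

**Compound list**

1 | (+)-sclareolide, (3aR,5aS,9aS,9bR)-3a,6,6,9a-tetramethyldecahydronaphtho[2,1-b]furan-2(1H)-one | C[C@]12CCCC([C@@H]1CC[C@@]3([C@@H]2CC(=O)O3)C)(C)C | starting material
2 | 2-[(4aS,8aS)-2,5,5,8a-tetramethyl-3,4,4a,5,6,7,8,8a-octahydronaphthalen-1-yl]acetic acid | CC1=C(CC(=O)O)[C@@]2(C)CCCC(C)(C)[C@@H]2CC1 | intermediate
3 | methyl 2-[(4aS,8aS)-2,5,5,8a-tetramethyl-3,4,4a,5,6,7,8,8a-octahydronaphthalen-1-yl]acetate | CC1=C(CC(=O)OC)[C@@]2(C)CCCC(C)(C)[C@@H]2CC1 | intermediate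
4 | 2-[(4aS,8aS)-2,5,5,8a-tetramethyl-3,4,4a,5,6,7,8,8a-octahydronaphthalen-1-yl]ethan-1-ol | CC1=C(CCO)[C@@]2(C)CCCC(C)(C)[C@@H]2CC1 | intermediate
5 | (4aS,8aS)-1-(2-bromoethyl)-2,5,5,8a-tetramethyl-3,4,4a,5,6,7,8,8a-octahydronaphthalene | CC1=C(CCBr)[C@@]2(C)CCCC(C)(C)[C@@H]2CC1 | intermediate
6 | propargyl alcohol (prop-2-yn-1-ol) | C#CCO | starting material
7 | {2-[(4aS,8aS)-2,5,5,8a-tetramethyl-3,4,4a,5,6,7,8,8a-octahydronaphthalen-1-yl]ethyl}magnesium bromide | CC1=C(CC[Mg]Br)[C@@]2(C)CCCC(C)(C)[C@@H]2CC1 | intermediate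
8 | 4-{2-[(4aS,8aS)-2,5,5,8a-tetramethyl-3,4,4a,5,6,7,8,8a-octahydronaphthalen-1-yl]ethyl}-2,5-dihydro-1,2-oxamagnesole (cyclic vinylmagnesium alkoxide) | CC1=C(CCC3=C[Mg]OC3)[C@@]2(C)CCCC(C)(C)[C@@H]2CC1 | intermediate
9 | (Z)-3-iodo-2-{2-[(4aS,8aS)-2,5,5,8a-tetramethyl-3,4,4a,5,6,7,8,8a-octahydronaphthalen-1-yl]ethyl}prop-2-en-1-ol | CC1=C(CC/C(=C/I)CO)[C@@]2(C)CCCC(C)(C)[C@@H]2CC1 | intermediate
10 | (S)-5-(hydroxymethyl)dihydrofuran-2(3H)-one | OC[C@H]1OC(=O)CC1 | starting material
11 | (S)-5-(iodomethyl)dihydrofuran-2(3H)-one | IC[C@H]1OC(=O)CC1 | intermediate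
12 | (S)-5-[(Z)-3-(hydroxymethyl)-5-((4aS,8aS)-2,5,5,8a-tetramethyl-3,4,4a,5,6,7,8,8a-octahydronaphthalen-1-yl)pent-2-en-1-yl]dihydrofuran-2(3H)-one | CC1=C(CC/C(=C/C[C@H]2OC(=O)CC2)CO)[C@@]2(C)CCCC(C)(C)[C@@H]2CC1 | intermediate
13 | 3-(phenylselanyl) derivative of 12 (both C3 epimers; lactone C5 unchanged) | CC1=C(CC/C(=C/C[C@H]2OC(=O)C([Se]c3ccccc3)C2)CO)[C@@]2(C)CCCC(C)(C)[C@@H]2CC1 | intermediate
14 | 3-(phenylseleninyl) derivative of 12 (selenoxide of 13) | CC1=C(CC/C(=C/C[C@H]2OC(=O)C([Se](=O)c3ccccc3)C2)CO)[C@@]2(C)CCCC(C)(C)[C@@H]2CC1 | intermediate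
15 | (R)-5-[(Z)-3-(hydroxymethyl)-5-((4aS,8aS)-2,5,5,8a-tetramethyl-3,4,4a,5,6,7,8,8a-octahydronaphthalen-1-yl)pent-2-en-1-yl]furan-2(5H)-one | CC1=C(CC/C(=C/C[C@H]2OC(=O)C=C2)CO)[C@@]2(C)CCCC(C)(C)[C@@H]2CC1 | intermediate
16 | 16-epi-luffarin L, (R)-4-(hydroxymethyl)-5-[(Z)-3-(hydroxymethyl)-5-((4aS,8aS)-2,5,5,8a-tetramethyl-3,4,4a,5,6,7,8,8a-octahydronaphthalen-1-yl)pent-2-en-1-yl]furan-2(5H)-one | CC1=C(CC/C(=C/C[C@H]2OC(=O)C=C2CO)CO)[C@@]2(C)CCCC(C)(C)[C@@H]2CC1 | target

**Summary**

Total step count: 8.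
Longest linear sequence: 7 steps (1 → 3 → 4 → 5 → 9 → 12 → 15 → 16; steps 1, 2, 3, 4, 6, 7 and 8).

**Three steps most likely to fail**

Step 8 (the new reaction). The risks are simple Giese reduction to the saturated hydroxymethyl lactone and poor turnover of the cobalt cycle. The fallback uses known chemistry, sets out from 15 and comes back at 16. Copper-mediated conjugate addition of the Tamao hydroxymethyl-anion equivalent (i-PrO)Me2SiCH2MgCl (3 equiv, the first consumed by the free OH) with CuI and Me3SiCl in THF at −78 °C occurs anti to the C15 chain, and trapping of the enolate with PhSeBr gives the trans,trans silylmethyl selenide lactone F1. H2O2, KF and KHCO3 in THF–MeOH then perform the Tamao oxidation of C–Si to C–OH and the selenoxide syn-elimination in one flask to give 16.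

Step 6 (electroreductive union). The risks are homocoupling of 9, protodeiodination, or erosion of the alkene geometry at nickel. The fallback replaces the radical coupling by a polar epoxide opening; it sets out from 8 (the chelate of step 4, used before the iodine quench) and from 10, and comes back at 12. TsCl and pyridine convert 10 into [(2S)-5-oxotetrahydrofuran-2-yl]methyl 4-methylbenzenesulfonate F2. NaOMe in MeOH at 0 °C opens the lactone and the freed alkoxide closes the epoxide, giving methyl 3-[(2S)-oxiran-2-yl]propanoate F3 with the oxygen kept on the stereocentre. Chelate 8 with CuI (10 mol %) in THF at −30 °C opens F3 at its CH2 terminus, and the resulting γ-alkoxy ester lactonises on work-up with TsOH to 12.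

Step 4 (anti-carbomagnesiation with the Grignard reagent as limiting component). The risks are protonation of 7 by the alkyne C–H and low conversion. The fallback moves the union to the C12–C13 bond; it sets out from 5, 6 and 11 and comes back at 12. Photoinduced copper-catalysed alkylation of the terminal alkyne 6 with iodide 11 (CuCl, 2,2':6',2''-terpyridine, K2CO3, MeCN, blue LEDs) gives (S)-5-(4-hydroxybut-2-yn-1-yl)dihydrofuran-2(3H)-one F4. Syn-hydrostannation with Bu3SnH and PdCl2(PPh3)2 in THF, with tin going to the carbinol-bearing carbon, gives (S)-5-[(E)-4-hydroxy-3-(tributylstannyl)but-2-en-1-yl]dihydrofuran-2(3H)-one F5. I2 in CH2Cl2 gives (S)-5-[(E)-4-hydroxy-3-iodobut-2-en-1-yl]dihydrofuran-2(3H)-one F6 with retention. F6 is then coupled with bromide 5 under the electrolysis conditions of step 6 (NaI converts 5 into the iodide in the cell), which gives 12 with the same alkene geometry.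

Further compounds
F1 | step 8 | (3,4-trans,4,5-trans)-4-{[dimethyl(propan-2-yloxy)silyl]methyl}-5-[(Z)-3-(hydroxymethyl)-5-((4aS,8aS)-2,5,5,8a-tetramethyl-3,4,4a,5,6,7,8,8a-octahydronaphthalen-1-yl)pent-2-en-1-yl]-3-(phenylselanyl)dihydrofuran-2(3H)-one | CC1=C(CC/C(=C/C[C@H]2OC(=O)[C@@H]([Se]c3ccccc3)[C@@H]2C[Si](C)(C)OC(C)C)CO)[C@@]2(C)CCCC(C)(C)[C@@H]2CC1
F2 | step 6 | [(2S)-5-oxotetrahydrofuran-2-yl]methyl 4-methylbenzenesulfonate | Cc1ccc(cc1)S(=O)(=O)OC[C@H]1OC(=O)CC1
F3 | step 6 | methyl 3-[(2S)-oxiran-2-yl]propanoate | COC(=O)CC[C@H]1CO1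
F4 | step 4 | (S)-5-(4-hydroxybut-2-yn-1-yl)dihydrofuran-2(3H)-one | OCC#CC[C@H]1OC(=O)CC1
F5 | step 4 | (S)-5-[(E)-4-hydroxy-3-(tributylstannyl)but-2-en-1-yl]dihydrofuran-2(3H)-one | CCCC[Sn](CCCC)(CCCC)/C(=C/C[C@H]1OC(=O)CC1)CO
F6 | step 4 | (S)-5-[(E)-4-hydroxy-3-iodobut-2-en-1-yl]dihydrofuran-2(3H)-one | I/C(=C/C[C@H]1OC(=O)CC1)CO
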